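**Retrosynthetic overview**
1. C9′=C10′ is cut by a Julia–Kocienski olefination into enal 13 and the (Z)-hex-3-enyl tetrazolyl sulfone 17; 13 comes from terminal alkene 12 by cross-metathesis with crotonaldehyde.
2. The C3–CH2CO2Me bond comes from the peroxycarbenium ion of ethoxydioxolane 11 and an acetate silyl ketene acetal, which sets C3 anti to the C5 chain.
3. The key C3–C4 bond joins α-silylperoxy aldehyde 5 to the α-ethoxy ylide 9, an acetyl anion equivalent; acid then closes the 1,2-dioxolane, the only ring, by hydroperoxide addition to the enol ether.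
4. The C5–OO bond comes from perhydrolysis, with inversion, of (R)-epoxide 2, made from dec-9-en-2-one 1 by catalytic asymmetric Corey–Chaykovsky methylenation.

Locants: ring O1–O2–C3(acetate)–C4–C5(chain); side chain C1′–C15′ counted from C5.

Assumption: the LaLi3[(R)-BINOL-ate]3 catalyst is taken to give the (R)-oxirane 2 from 1; if the first run shows the opposite sense, the catalyst from (S)-BINOL is used and nothing else changes.

**Route**

Step 1
Reactants: 1 dec-9-en-2-one
Product: 2 (2R)-2-methyl-2-(oct-7-en-1-yl)oxirane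
Conditions: Me3S(O)I, NaH, THF (ylide preformed, 1.2 equiv); LaLi3[(R)-BINOL-ate]3 (5 mol %, from La(OiPr)3, (R)-BINOL, n-BuLi), (2,4,6-(MeO)3C6H2)3P=O (5 mol %), 5 Å MS, THF, rt
Reagents that add atoms: trimethylsulfoxonium iodide, C[S+](C)(C)=O.[I-] (delivers CH2 through its ylide)
Why: Catalytic asymmetric Corey–Chaykovsky epoxidation, in which the La/Li binaphthoxide binds the methyl ketone and steers the sulfoxonium ylide to one carbonyl face, setting the quaternary centre that becomes C5 (alkyl methyl ketones typically give above 90% ee) while the remote alkene is inert to the ylide.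

Step 2
Reactants: 2 (2R)-2-methyl-2-(oct-7-en-1-yl)oxirane
Product: 3 (2S)-2-hydroperoxy-2-methyldec-9-en-1-ol
Conditions: H2O2 (about 3 M in Et2O, dried over MgSO4, 5 equiv), H3PMo12O40 (3 mol %), Et2O, rt
Reagents that add atoms: hydrogen peroxide, OO
Why: Molybdenum-catalysed perhydrolysis of a 2,2-disubstituted oxirane, in which H2O2 opens the activated epoxide at the tertiary carbon in a borderline SN2 event with inversion, so the (R)-epoxide gives the (S)-tertiary hydroperoxide (C5 of the target) and leaves the C4 carbinol.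

Step 3
Reactants: 3 (2S)-2-hydroperoxy-2-methyldec-9-en-1-ol
Product: 4 (2S)-2-methyl-2-[(triethylsilyl)peroxy]dec-9-en-1-ol
Conditions: Et3SiCl (1.05 equiv), Et3N (1.2 equiv), CH2Cl2, −78 → −40 °C
Reagents that add atoms: chlorotriethylsilane, CC[Si](Cl)(CC)CC
Why: Chemoselective O-silylation, in which the more acidic and alpha-effect-activated hydroperoxide (pKa about 12.5) is silylated ahead of the neutral primary alcohol (pKa about 16) at low temperature, masking OOH so that the alcohol can be oxidised without Hock-type cleavage.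

Step 4
Reactants: 4 (2S)-2-methyl-2-[(triethylsilyl)peroxy]dec-9-en-1-ol
Product: 5 (2S)-2-methyl-2-[(triethylsilyl)peroxy]dec-9-enal
Conditions: Dess–Martin periodinane (1.3 equiv), pyridine (3 equiv), CH2Cl2, 0 °C; crude 5 used at once
Reagents that add atoms: none
Why: Dess–Martin oxidation of the neopentyl-type primary alcohol under buffered conditions; the α-carbon is quaternary, so the α-peroxy aldehyde can neither enolise nor undergo Kornblum–DeLaMare fragmentation and C5 is not at risk.

Step 5
Reactants: 6 triphenylphosphine; 7 1-chloroethyl ethyl ether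
Product: 8 (1-ethoxyethyl)triphenylphosphonium chloride
Conditions: toluene, 0 °C → rt, 12 h; salt filtered and dried under vacuum
Reagents that add atoms: none
Why: Quaternisation of PPh3 by an α-chloro ether through its oxocarbenium ion, the same reaction that gives the methoxymethyl Wittig salt.

Step 6
Reactants: 5 (2S)-2-methyl-2-[(triethylsilyl)peroxy]dec-9-enal; 8 (1-ethoxyethyl)triphenylphosphonium chloride
Product: 11 (5S)-3-ethoxy-3,5-dimethyl-5-(oct-7-en-1-yl)-1,2-dioxolane, via ylide 9 (not isolated), via enol ether 10 (not isolated)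
Conditions: 8 (1.6 equiv), KN(SiMe3)2 (1.5 equiv), THF, −78 → −40 °C; then 5, −78 → 0 °C; pentane, filter, concentrate; then pyridinium p-toluenesulfonate (10 mol %), EtOH, 0 °C → rt
Reagents that add atoms: none
Why: Wittig olefination with the α-ethoxy ylide, an acetyl anion equivalent, makes the C3–C4 bond by attack of the future C3 carbonyl carbon on the aldehyde carbon (two centres that are both electrophilic in the normal aldol sense), and acidic ethanol then removes the silyl group and lets the hydroperoxide add 5-exo to the protonated enol ether (peroxyketalisation), closing the dioxolane with C5 untouched and C3 as an inconsequential epimer mixture.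

Step 7
Reactants: 11 (5S)-3-ethoxy-3,5-dimethyl-5-(oct-7-en-1-yl)-1,2-dioxolane
Product: 12 methyl 2-[(3R,5S)-3,5-dimethyl-5-(oct-7-en-1-yl)-1,2-dioxolan-3-yl]acetate
Conditions: CH2=C(OMe)OSiMe2tBu (3 equiv), TiCl4 (1.2 equiv), CH2Cl2, −78 °C; chromatography
Reagents that add atoms: 1-(tert-butyldimethylsilyloxy)-1-methoxyethene, C=C(OC)O[Si](C)(C)C(C)(C)C
Why: Lewis-acid ionisation of the peroxyketal to a planar peroxycarbenium ion and Mukaiyama-type capture by the silyl ketene acetal, which enters anti to the larger C5 substituent (the octenyl chain) and so gives mainly the (3R,5S) isomer with the acetate trans to the chain; the selectivity is expected to be modest and the minor 3S epimer is removed by chromatography.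

Step 8
Reactants: 12 methyl 2-[(3R,5S)-3,5-dimethyl-5-(oct-7-en-1-yl)-1,2-dioxolan-3-yl]acetate
Product: 13 methyl 2-[(3R,5S)-3,5-dimethyl-5-[(7E)-9-oxonon-7-en-1-yl]-1,2-dioxolan-3-yl]acetate
Conditions: (E)-but-2-enal (5 equiv), second-generation Hoveyda–Grubbs catalyst RuCl2(SIMes)(=CH–C6H4-2-OiPr) (5 mol %), CH2Cl2, 40 °C
Reagents that add atoms: (E)-but-2-enal, C/C=C/C=O
Why: Olefin cross-metathesis of an unhindered terminal alkene with crotonaldehyde gives the (E)-enal under thermodynamic control, and ruthenium alkylidenes tolerate dialkyl peroxides.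

Step 9
Reactants: 14 (3Z)-hex-3-en-1-ol; 15 1-phenyl-1H-tetrazole-5-thiol
Product: 16 5-{[(3Z)-hex-3-en-1-yl]sulfanyl}-1-phenyl-1H-tetrazole
Conditions: PPh3 (6), diisopropyl azodicarboxylate, THF, 0 °C → rt
Reagents that add atoms: none
Why: Mitsunobu thioetherification of the primary alcohol with the acidic tetrazolethiol, in which the Z-alkene takes no part.

Step 10
Reactants: 16 5-{[(3Z)-hex-3-en-1-yl]sulfanyl}-1-phenyl-1H-tetrazole
Product: 17 5-{[(3Z)-hex-3-en-1-yl]sulfonyl}-1-phenyl-1H-tetrazole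
Conditions: H2O2 (30% aq, 5 equiv), (NH4)6Mo7O24·4H2O (10 mol %), EtOH, 0 °C → rt
Reagents that add atoms: hydrogen peroxide, OO
Why: Molybdate-catalysed sulfide-to-sulfone oxidation, which is selective for sulfur over the isolated Z-alkene.

Step 11
Reactants: 13 methyl 2-[(3R,5S)-3,5-dimethyl-5-[(7E)-9-oxonon-7-en-1-yl]-1,2-dioxolan-3-yl]acetate; 17 5-{[(3Z)-hex-3-en-1-yl]sulfonyl}-1-phenyl-1H-tetrazole
Product: 19 methyl 2-[(3R,5S)-3,5-dimethyl-5-[(7E,9E,12Z)-pentadeca-7,9,12-trien-1-yl]-1,2-dioxolan-3-yl]acetate, via sulfonyl carbanion 18 (not isolated)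
Conditions: 17 (1.3 equiv), KN(SiMe3)2 (1.25 equiv), DME, −78 °C, 20 min; then 13, −78 → −20 °C; chromatography
Reagents that add atoms: none
Why: Julia–Kocienski olefination, in which addition of the metalated tetrazolyl sulfone to the enal, Smiles rearrangement and anti-elimination of SO2 and tetrazololate form the C9′=C10′ bond E-selectively, while the 7E and 12Z alkenes and both quaternary peroxide carbons (no α-hydrogens) are untouched at −78 °C.

**Compound list**
1 | dec-9-en-2-one | CC(=O)CCCCCCC=C | starting material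
2 | (2R)-2-methyl-2-(oct-7-en-1-yl)oxirane | C=CCCCCCC[C@]1(C)CO1 | intermediate
3 | (2S)-2-hydroperoxy-2-methyldec-9-en-1-ol | C=CCCCCCC[C@@](OO)(C)CO | intermediate
4 | (2S)-2-methyl-2-[(triethylsilyl)peroxy]dec-9-en-1-ol | C=CCCCCCC[C@@](OO[Si](CC)(CC)CC)(C)CO | intermediate
5 | (2S)-2-methyl-2-[(triethylsilyl)peroxy]dec-9-enal | C=CCCCCCC[C@@](OO[Si](CC)(CC)CC)(C)C=O | intermediate
6 | triphenylphosphine | c1ccc(cc1)P(c1ccccc1)c1ccccc1 | starting material
7 | 1-chloroethyl ethyl ether | CCOC(C)Cl | starting material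
8 | (1-ethoxyethyl)triphenylphosphonium chloride | CCOC(C)[P+](c1ccccc1)(c1ccccc1)c1ccccc1.[Cl-] | intermediate
9 | (1-ethoxyethylidene)triphenylphosphorane | CCOC(C)=P(c1ccccc1)(c1ccccc1)c1ccccc1 | intermediate
10 | (4S)-2-ethoxy-4-methyl-4-[(triethylsilyl)peroxy]dodeca-2,11-diene (E/Z mixture) | C=CCCCCCC[C@@](OO[Si](CC)(CC)CC)(C)C=C(C)OCC | intermediate
11 | (5S)-3-ethoxy-3,5-dimethyl-5-(oct-7-en-1-yl)-1,2-dioxolane (both C3 epimers) | C=CCCCCCC[C@@]1(C)CC(C)(OCC)OO1 | intermediate
12 | methyl 2-[(3R,5S)-3,5-dimethyl-5-(oct-7-en-1-yl)-1,2-dioxolan-3-yl]acetate | C=CCCCCCC[C@@]1(C)C[C@](C)(CC(=O)OC)OO1 | intermediate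
13 | methyl 2-[(3R,5S)-3,5-dimethyl-5-[(7E)-9-oxonon-7-en-1-yl]-1,2-dioxolan-3-yl]acetate | O=C/C=C/CCCCCC[C@@]1(C)C[C@](C)(CC(=O)OC)OO1 | intermediate
14 | (3Z)-hex-3-en-1-ol | CC/C=C\CCO | starting material
15 | 1-phenyl-1H-tetrazole-5-thiol | Sc1nnnn1-c1ccccc1 | starting material
16 | 5-{[(3Z)-hex-3-en-1-yl]sulfanyl}-1-phenyl-1H-tetrazole | CC/C=C\CCSc1nnnn1-c1ccccc1 | intermediate
17 | 5-{[(3Z)-hex-3-en-1-yl]sulfonyl}-1-phenyl-1H-tetrazole | CC/C=C\CCS(=O)(=O)c1nnnn1-c1ccccc1 | intermediate
18 | potassium (3Z)-1-[(1-phenyl-1H-tetrazol-5-yl)sulfonyl]hex-3-en-1-ide | CC/C=C\C[CH-]S(=O)(=O)c1nnnn1-c1ccccc1.[K+] | intermediate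
19 | methyl 2-[(3R,5S)-3,5-dimethyl-5-[(7E,9E,12Z)-pentadeca-7,9,12-trien-1-yl]-1,2-dioxolan-3-yl]acetate | CC/C=C\C/C=C/C=C/CCCCCC[C@@]1(C)C[C@](C)(CC(=O)OC)OO1 | target

**Step count and risks**

Total: 11 steps. Longest linear sequence: 8 steps (1, 2, 3, 4, 6, 7, 8, 11).

The three steps most likely to fail:

Step 6 is the main risk, because this Wittig/peroxyketalisation pairing is untested on an α-silylperoxy aldehyde. The ylide may attack silicon or the O–O bond, or add too slowly to the neopentyl aldehyde. The fallback sets out from 2 and keeps an acetyl anion equivalent but lets it meet the epoxide instead. 1-Ethoxyvinyllithium (ethyl vinyl ether, t-BuLi; BF3·OEt2, THF, −78 °C) opens 2 at CH2 to give enol ether carbinol (4R)-2-ethoxy-4-methyldodeca-1,11-dien-4-ol F2. Dilute HCl on work-up hydrolyses it to β-hydroxy ketone (4R)-4-hydroxy-4-methyldodec-11-en-2-one F3. NaBH4 gives diol (4R)-4-methyldodec-11-ene-2,4-diol F4. n-BuLi then TsCl sulfonylates only the secondary hydroxyl, giving monotosylate (4R)-4-hydroxy-4-methyldodec-11-en-2-yl 4-methylbenzenesulfonate F5, and KOtBu closes oxetane (4R)-2,4-dimethyl-4-(oct-7-en-1-yl)oxetane F6 with C5 retained. H2O2 with Me3SiOTf (Et2O, −78 °C) opens the oxetane at the tertiary carbon with inversion to hydroperoxy alcohol (4S)-4-hydroperoxy-4-methyldodec-11-en-2-ol F7. Et3SiCl/Et3N gives silyl peroxide (4S)-4-methyl-4-[(triethylsilyl)peroxy]dodec-11-en-2-ol F8, and Dess–Martin oxidation gives silylperoxy ketone (4S)-4-methyl-4-[(triethylsilyl)peroxy]dodec-11-en-2-one F9. Pyridinium p-toluenesulfonate in EtOH then returns the sequence to 11. The same C5–O bond is displaced with inversion as in the main route, so the same (5S) centre results.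

Step 3 may fail through competing silylation of the primary alcohol. The fallback sets out from 3 and removes the need for OOH/OH discrimination. Both oxygens are silylated (Et3SiCl 2.5 equiv, imidazole, DMF) to give bis-silyl compound triethyl{[(2S)-2-methyl-2-[(triethylsilyl)peroxy]dec-9-en-1-yl]oxy}silane F1. Swern conditions ((COCl)2, DMSO, CH2Cl2, −78 → −40 °C, then Et3N) oxidise the primary triethylsilyl ether directly to the aldehyde while the hindered tertiary silyl peroxide stays, returning to 5.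

Step 11 may fail because the sulfonyl carbanion can deprotonate the β-peroxy ester, triggering retro-oxa-Michael ring opening. E/Z leakage at C9′=C10′ is a lesser problem, handled on AgNO3-impregnated silica. The fallback sets out from 11 and carries out the base-mediated olefination before the ester exists. Cross-metathesis of 11 with (E)-but-2-enal (second-generation Hoveyda–Grubbs catalyst) gives enal (2E)-9-[(3S)-5-ethoxy-3,5-dimethyl-1,2-dioxolan-3-yl]non-2-enal F10. Julia–Kocienski olefination with 18 gives the base-stable triene peroxyketal (5S)-3-ethoxy-3,5-dimethyl-5-[(7E,9E,12Z)-pentadeca-7,9,12-trien-1-yl]-1,2-dioxolane F11. The TiCl4/silyl ketene acetal substitution of step 7 is then run last and returns to 19.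

Further compounds
F1 | step 3 | triethyl{[(2S)-2-methyl-2-[(triethylsilyl)peroxy]dec-9-en-1-yl]oxy}silane | C=CCCCCCC[C@@](OO[Si](CC)(CC)CC)(C)CO[Si](CC)(CC)CC
F2 | step 6 | (4R)-2-ethoxy-4-methyldodeca-1,11-dien-4-ol | C=CCCCCCC[C@](O)(C)CC(=C)OCC
F3 | step 6 | (4R)-4-hydroxy-4-methyldodec-11-en-2-one | C=CCCCCCC[C@](O)(C)CC(C)=O
F4 | step 6 | (4R)-4-methyldodec-11-ene-2,4-diol (both C2 epimers) | C=CCCCCCC[C@](O)(C)CC(C)O
F5 | step 6 | (4R)-4-hydroxy-4-methyldodec-11-en-2-yl 4-methylbenzenesulfonate (both C2 epimers) | C=CCCCCCC[C@](O)(C)CC(C)OS(=O)(=O)c1ccc(C)cc1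
F6 | step 6 | (4R)-2,4-dimethyl-4-(oct-7-en-1-yl)oxetane (both C2 epimers) | C=CCCCCCC[C@]1(C)CC(C)O1
F7 | step 6 | (4S)-4-hydroperoxy-4-methyldodec-11-en-2-ol (both C2 epimers) | C=CCCCCCC[C@@](OO)(C)CC(C)O
F8 | step 6 | (4S)-4-methyl-4-[(triethylsilyl)peroxy]dodec-11-en-2-ol (both C2 epimers) | C=CCCCCCC[C@@](OO[Si](CC)(CC)CC)(C)CC(C)O
F9 | step 6 | (4S)-4-methyl-4-[(triethylsilyl)peroxy]dodec-11-en-2-one | C=CCCCCCC[C@@](OO[Si](CC)(CC)CC)(C)CC(C)=O
F10 | step 11 | (2E)-9-[(3S)-5-ethoxy-3,5-dimethyl-1,2-dioxolan-3-yl]non-2-enal (both epimers at the ethoxy carbon) | O=C/C=C/CCCCCC[C@@]1(C)CC(C)(OCC)OO1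
F11 | step 11 | (5S)-3-ethoxy-3,5-dimethyl-5-[(7E,9E,12Z)-pentadeca-7,9,12-trien-1-yl]-1,2-dioxolane (both C3 epimers) | CC/C=C\C/C=C/C=C/CCCCCC[C@@]1(C)CC(C)(OCC)OO1
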